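**Plan**
- Retrosynthesis: the two acetates are removed. C1=O with C10=C14 is traced to a C1 silyl enol ether carrying a C14 pivalate (E1cB). The butenolide is opened at O–C12 and C7=C11 to a C6 ketone plus an α-keto ester.
- Enabling feature: in the ten-membered ring, C4=C5 and the C1(=O)–C10 unit are 1,5-related across C2–C3. This is the pattern left when the C1–C4 and C5–C10 bonds of a cyclohexane-fused bicyclo[2.2.0]hexane are cleaved.
- Re-forming those two bonds and cutting C1–C10 and C4–C5 gives a 3-substituted 5-silyloxycyclohexenone and a 1-silyloxy-2-methylcyclobutene; the enone is cut at C5=C10 (intramolecular olefination).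
- Forward: six-membered enone ring, then cyclobutane by photocycloaddition, then ten-membered ring by thermal opening, then butenolide, then unmasking and acetylation.
- Stereochemistry: C8 comes from a commercial (3R)-3-silyloxyglutarate-derived phosphonate; C6 from a reagent-controlled ketone reduction; Z-C4=C5 from the thermal opening. The four centres made in the photocycloaddition are erased.

Key step: step 9

Remark (numbering): atom numbers are those of the target skeleton: ring C1 (ketone), C2, C3, C4 (methyl C15), C5, C6 (lactone CH–O), C7, C8 (CH–OAc), C9, C10 (methylene C14); lactone C11, C12 (C=O), C13 (CH2OAc).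
Remark (assumption): 1 is taken as the commercial statin side-chain phosphonate in its (3R) form.
Remark (assumption): the E geometry written for the C1=C10 enol ether in 17 to 22 is the one expected from a chair-like diyl; it is lost in step 14 and does not affect the target.
Remark (assumption): in step 13 the fully substituted C7=C11 arm is taken as the large group of the ketone, so the (S)-oxazaborolidine gives 6R.

Step 1
Reactants: 1 methyl (3R)-3-[(tert-butyldimethylsilyl)oxy]-6-(dimethoxyphosphoryl)-5-oxohexanoate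
Product: 2 (3R)-3-[(tert-butyldimethylsilyl)oxy]-6-(dimethoxyphosphoryl)-5-oxohexanoic acid
Conditions: LiOH·H2O (2.2 equiv), THF/H2O, 0 °C; then 1 M HCl to pH 3
Reagents that add atoms: lithium hydroxide, [Li+].[OH-]
Why: Ester saponification; the first equivalent of hydroxide holds the β-ketophosphonate as its enolate, which protects the ketone and prevents loss of the C8 silyloxy group.

Step 2
Reactants: 2 (3R)-3-[(tert-butyldimethylsilyl)oxy]-6-(dimethoxyphosphoryl)-5-oxohexanoic acid
Product: 5 (4S)-4-[(tert-butyldimethylsilyl)oxy]-7-(dimethoxyphosphoryl)-2,6-dioxoheptyl 2,2-dimethylpropanoate, via mixed isobutyl carbonic anhydride 3 (not isolated), via diazoketone 4 (not isolated)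
Conditions: iBuOCOCl, N-methylmorpholine, THF, −15 °C; CH2N2, Et2O, 0 °C; then PivOH, Rh2(OAc)4 (cat.), CH2Cl2, rt
Reagents that add atoms: diazomethane, C=[N+]=[N-]; pivalic acid, CC(C)(C)C(=O)O
Why: Arndt–Eistert-type acylation of diazomethane by the mixed anhydride gives the diazoketone, and Rh2(OAc)4-catalysed carbenoid O–H insertion into pivalic acid gives the pivaloyloxymethyl ketone (C10, C14) without touching C8.

Step 3
Reactants: 5 (4S)-4-[(tert-butyldimethylsilyl)oxy]-7-(dimethoxyphosphoryl)-2,6-dioxoheptyl 2,2-dimethylpropanoate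
Product: 6 (5S)-5-[(tert-butyldimethylsilyl)oxy]-3-[(pivaloyloxy)methyl]cyclohex-2-en-1-one
Conditions: LiCl, iPr2NEt, MeCN, rt, high dilution
Reagents that add atoms: none
Why: Intramolecular Horner–Wadsworth–Emmons olefination under Masamune–Roush conditions: the phosphonate carbon C5 closes on the C10 ketone in a six-membered mode and gives the C5=C10 enone regiospecifically, the weak amine base sparing the β-silyloxy group.

Step 4
Reactants: 7 cyclobutanone
Product: 8 cyclobutanone N,N-dimethylhydrazone
Conditions: Me2NNH2, AcOH (cat.), neat, 60 °C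
Reagents that add atoms: 1,1-dimethylhydrazine, CN(C)N
Why: Hydrazone condensation gives an azaenolate precursor that avoids the self-aldol of cyclobutanone in the alkylation that follows.

Step 5
Reactants: 8 cyclobutanone N,N-dimethylhydrazone
Product: 10 2-methylcyclobutanone (racemic), via methylated hydrazone 9 (not isolated)
Conditions: LiN(iPr)2 (LDA), THF, −78 → 0 °C; MeI, −78 °C → rt; then aq. oxalic acid, pentane, rt
Reagents that add atoms: iodomethane, CI; water, O
Why: Azaenolate monoalkylation (hydrazone method), then hydrolysis to the ketone; the new centre is racemic and becomes sp2 in step 6.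

Step 6
Reactants: 10 2-methylcyclobutanone (racemic)
Product: 11 1-[(tert-butyldimethylsilyl)oxy]-2-methylcyclobut-1-ene
Conditions: TBSCl, NaI, Et3N, MeCN, 40 °C; distillation
Reagents that add atoms: tert-butyldimethylsilyl chloride, CC(C)(C)[Si](C)(C)Cl
Why: Thermodynamic enol silylation with silyl iodide made in situ favours the tetrasubstituted silyl enol ether; the minor regioisomer is removed by distillation.

Step 7
Reactants: 12 ethyl 2-(hydroxymethyl)prop-2-enoate
Product: 13 ethyl 2-{[(tert-butyldimethylsilyl)oxy]methyl}prop-2-enoate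
Conditions: TBSCl, imidazole, CH2Cl2, 0 °C → rt
Reagents that add atoms: tert-butyldimethylsilyl chloride, CC(C)(C)[Si](C)(C)Cl
Why: Imidazole-promoted silylation of the primary alcohol, which will carry C13 as a bulky non-acyl ether through the enolate chemistry.

Step 8
Reactants: 13 ethyl 2-{[(tert-butyldimethylsilyl)oxy]methyl}prop-2-enoate
Product: 15 ethyl 3-[(tert-butyldimethylsilyl)oxy]-2-oxopropanoate, via ozonide 14 (not isolated)
Conditions: O3, CH2Cl2, −78 °C; Me2S, −78 °C → rt
Reagents that add atoms: ozone, [O-][O+]=O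
Why: Ozonolysis of the 1,1-disubstituted acrylate with reductive work-up gives the α-keto ester (C11 to C13 unit).

Step 9
Reactants: 6 (5S)-5-[(tert-butyldimethylsilyl)oxy]-3-[(pivaloyloxy)methyl]cyclohex-2-en-1-one; 11 1-[(tert-butyldimethylsilyl)oxy]-2-methylcyclobut-1-ene
Product: 16 cis-anti-cis photoadduct 2,9-bis[(tert-butyldimethylsilyl)oxy]-5-methyl-1-[(pivaloyloxy)methyl]tricyclo[4.4.0.0(2,5)]decan-7-one (9S; central cyclobutane anti to the C8 silyloxy group)
Conditions: hν 350 nm (Pyrex), 11 (5 equiv), CH2Cl2, −40 °C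
Reagents that add atoms: none
Why: The enone triplet of 6 adds to the electron-rich cyclobutene 11 through a triplet 1,4-diradical, and the four-membered ring closes by radical recombination after spin inversion; this is the enone–alkene [2+2] photocycloaddition known for cyclohexenones with 1,2-disubstituted cyclobutenes. The one ring closed, the central cyclobutane C1–C4–C5–C10, therefore forms by stepwise diradical collapse, and it completes the bicyclo[2.2.0]hexane. The selectivity the route needs is head-to-tail regiochemistry (C1–C10 and C4–C5 bonds), secured by the silyloxy donor on C1 pairing with the enone β-carbon C10. Of the new stereocentres, C5 and C10 are cis because a trans six–four fusion is strained, C1 and C4 are cis by the geometry of the cyclobutene, the two outer rings are anti because the cyclobutene methylenes avoid the cyclohexanone ring, and the face anti to the C8 silyloxy group is attacked. None of these four centres survives step 10, so minor diastereomers cost yield but not stereochemical integrity.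

Step 10
Reactants: 16 cis-anti-cis photoadduct 2,9-bis[(tert-butyldimethylsilyl)oxy]-5-methyl-1-[(pivaloyloxy)methyl]tricyclo[4.4.0.0(2,5)]decan-7-one
Product: 17 (2Z,6E,9S)-6,9-bis[(tert-butyldimethylsilyl)oxy]-3-methyl-7-[(pivaloyloxy)methyl]cyclodeca-2,6-dien-1-one
Conditions: PhMe (degassed, dilute, base-washed sealed tube), BHT (cat.), 180 °C
Reagents that add atoms: none
Why: Thermal opening of the bicyclo[2.2.0]hexane: homolysis of the strained C1–C4 bond gives a cyclohexane-1,4-diyl (α-silyloxy radical at C1, tertiary radical at C4), and β-scission of C5–C10 (formal retro-[2+2] in the crossed sense) gives the C1=C10 silyl enol ether and C4=C5 conjugated to the C6 ketone; in the chair-like diyl the C4 methyl should push the C5–C6 bond axial, which puts C6 cis to C3 (Z).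

Step 11
Reactants: 17 (2Z,6E,9S)-6,9-bis[(tert-butyldimethylsilyl)oxy]-3-methyl-7-[(pivaloyloxy)methyl]cyclodeca-2,6-dien-1-one; 15 ethyl 3-[(tert-butyldimethylsilyl)oxy]-2-oxopropanoate
Product: 18 aldol adduct ethyl 2-{(3Z,7E,10S)-7,10-bis[(tert-butyldimethylsilyl)oxy]-4-methyl-2-oxo-8-[(pivaloyloxy)methyl]cyclodeca-3,7-dien-1-yl}-3-[(tert-butyldimethylsilyl)oxy]-2-hydroxypropanoate (epimers at C7 and C11)
Conditions: LiN(iPr)2 (LDA), THF, −78 °C; 15, −78 °C; AcOH quench at −78 °C
Reagents that add atoms: none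
Why: Kinetic α′-deprotonation of the enone at C7 and aldol addition of the lithium enolate to the ketone carbonyl of the α-keto ester; the pivalate has no α-hydrogen, the C8 silyloxy group is retained at −78 °C, and the two new centres (C7, C11) are removed in step 12.

Step 12
Reactants: 18 aldol adduct (epimers at C7 and C11)
Product: 20 ethyl (2Z)-2-{(3Z,7E,10S)-7,10-bis[(tert-butyldimethylsilyl)oxy]-4-methyl-2-oxo-8-[(pivaloyloxy)methyl]cyclodeca-3,7-dien-1-ylidene}-3-[(tert-butyldimethylsilyl)oxy]propanoate (C7=C11; ester cis to the C6 carbonyl), via tertiary mesylate 19 (not isolated)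
Conditions: MsCl, Et3N (excess), CH2Cl2, −20 → 0 °C
Reagents that add atoms: none
Why: Sulfene mesylation of the tertiary alcohol and E1cB elimination through the C6 enolate complete an aldol condensation, mesylate leaving far faster than the C8 silyloxy group; the flat ester is expected to sit next to the enolate oxygen and the bulky silyloxymethyl group to turn toward C8–H, which gives the ester cis to C6.

Step 13
Reactants: 20 (Z)-alkylidene keto ester
Product: 22 (4Z,6R,8S)-1,8,13-tris[(tert-butyldimethylsilyl)oxy]-14-(pivaloyloxy)germacra-1(10),4,7(11)-trien-12,6-olide (1(10)E enol ether), via 6R hydroxy ester 21 (not isolated)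
Conditions: (S)-Me-CBS oxazaborolidine, catecholborane, PhMe, −78 °C; pH 7 buffer; SiO2, CH2Cl2, rt
Reagents that add atoms: none
Why: Corey–Bakshi–Shibata reduction: reagent-controlled 1,2-hydride delivery to the C6 ketone, with the fully substituted C7=C11 arm as the large group, should set 6R, and the cis γ-hydroxy ester then lactonises to the butenolide.

Step 14
Reactants: 22 (4Z,6R,8S)-1,8,13-tris[(tert-butyldimethylsilyl)oxy]-14-(pivaloyloxy)germacra-1(10),4,7(11)-trien-12,6-olide
Product: 24 (4Z,6R,8S)-8,13-bis[(tert-butyldimethylsilyl)oxy]-1-oxogermacra-4,7(11),10(14)-trien-12,6-olide, via tetrabutylammonium enolate 23 (not isolated)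
Conditions: Bu4N[Ph3SiF2] (TBAT, 1.2 equiv), THF, 0 °C
Reagents that add atoms: none
Why: Fluoride cleaves the silyl enol ether and the C1 enolate expels the β-pivaloyloxy group from C14 (E1cB), giving the C1 ketone and the C10=C14 methylene; the anhydrous, weakly basic fluoride source should leave the alkyl silyl ethers and the acidic C6–H untouched.

Step 15
Reactants: 24 (4Z,6R,8S)-8,13-bis[(tert-butyldimethylsilyl)oxy]-1-oxogermacra-4,7(11),10(14)-trien-12,6-olide
Product: 25 (4Z,6R,8S)-8,13-dihydroxy-1-oxogermacra-4,7(11),10(14)-trien-12,6-olide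
Conditions: HF·pyridine, pyridine, THF, 0 °C → rt
Reagents that add atoms: none
Why: Acidic fluoride desilylation of the primary and the secondary silyl ether, under which no alkoxide is formed that could add to the methylene ketone or epimerise C6.

Step 16
Reactants: 25 (4Z,6R,8S)-8,13-dihydroxy-1-oxogermacra-4,7(11),10(14)-trien-12,6-olide
Product: 26 (4Z,6R,8S)-8,13-diacetoxy-1-oxogermacra-4,7(11),10(14)-trien-12,6-olide (CNP0239761.1)
Conditions: Ac2O, pyridine, DMAP (cat.), CH2Cl2, 0 °C
Reagents that add atoms: acetic anhydride, CC(=O)OC(C)=O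
Why: DMAP-catalysed acetylation (esterification) of the C13 primary and C8 secondary hydroxyl groups completes the target without affecting a stereocentre.

**Compound list**
1 | methyl (3R)-3-[(tert-butyldimethylsilyl)oxy]-6-(dimethoxyphosphoryl)-5-oxohexanoate | COC(=O)C[C@H](O[Si](C)(C)C(C)(C)C)CC(=O)CP(=O)(OC)OC | starting material
2 | (3R)-3-[(tert-butyldimethylsilyl)oxy]-6-(dimethoxyphosphoryl)-5-oxohexanoic acid | OC(=O)C[C@H](O[Si](C)(C)C(C)(C)C)CC(=O)CP(=O)(OC)OC | intermediate
3 | mixed isobutyl carbonic anhydride of 2 | CC(C)COC(=O)OC(=O)C[C@H](O[Si](C)(C)C(C)(C)C)CC(=O)CP(=O)(OC)OC | intermediate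
4 | dimethyl [(4S)-4-[(tert-butyldimethylsilyl)oxy]-7-diazo-2,6-dioxoheptyl]phosphonate | [N-]=[N+]=CC(=O)C[C@H](O[Si](C)(C)C(C)(C)C)CC(=O)CP(=O)(OC)OC | intermediate
5 | (4S)-4-[(tert-butyldimethylsilyl)oxy]-7-(dimethoxyphosphoryl)-2,6-dioxoheptyl 2,2-dimethylpropanoate | CC(C)(C)C(=O)OCC(=O)C[C@H](O[Si](C)(C)C(C)(C)C)CC(=O)CP(=O)(OC)OC | intermediate
6 | (5S)-5-[(tert-butyldimethylsilyl)oxy]-3-[(pivaloyloxy)methyl]cyclohex-2-en-1-one | O=C1C=C(COC(=O)C(C)(C)C)C[C@H](O[Si](C)(C)C(C)(C)C)C1 | intermediate
7 | cyclobutanone | O=C1CCC1 | starting material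
8 | cyclobutanone N,N-dimethylhydrazone | CN(C)N=C1CCC1 | intermediate
9 | 2-methylcyclobutanone N,N-dimethylhydrazone (racemic) | CC1CCC1=NN(C)C | intermediate
10 | 2-methylcyclobutanone (racemic) | CC1CCC1=O | intermediate
11 | 1-[(tert-butyldimethylsilyl)oxy]-2-methylcyclobut-1-ene | CC1=C(O[Si](C)(C)C(C)(C)C)CC1 | intermediate
12 | ethyl 2-(hydroxymethyl)prop-2-enoate | C=C(CO)C(=O)OCC | starting material
13 | ethyl 2-{[(tert-butyldimethylsilyl)oxy]methyl}prop-2-enoate | C=C(CO[Si](C)(C)C(C)(C)C)C(=O)OCC | intermediate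
14 | ozonide, ethyl 3-{[(tert-butyldimethylsilyl)oxy]methyl}-1,2,4-trioxolane-3-carboxylate | CCOC(=O)C1(CO[Si](C)(C)C(C)(C)C)OCOO1 | intermediate
15 | ethyl 3-[(tert-butyldimethylsilyl)oxy]-2-oxopropanoate | CCOC(=O)C(=O)CO[Si](C)(C)C(C)(C)C | intermediate
16 | cis-anti-cis photoadduct, 2,9-bis[(tert-butyldimethylsilyl)oxy]-5-methyl-1-[(pivaloyloxy)methyl]tricyclo[4.4.0.0(2,5)]decan-7-one (9S) | O=C1C[C@@H](O[Si](C)(C)C(C)(C)C)C[C@@]2(COC(=O)C(C)(C)C)[C@@H]1[C@]3(C)CC[C@@]32O[Si](C)(C)C(C)(C)C | intermediate
17 | (2Z,6E,9S)-6,9-bis[(tert-butyldimethylsilyl)oxy]-3-methyl-7-[(pivaloyloxy)methyl]cyclodeca-2,6-dien-1-one | C1[C@H](O[Si](C)(C)C(C)(C)C)CC(=O)/C=C(/C)CC/C(O[Si](C)(C)C(C)(C)C)=C1\COC(=O)C(C)(C)C | intermediate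
18 | aldol adduct of 17 at C7 with 15 (tertiary alcohol at C11; epimers at C7 and C11) | C1[C@H](O[Si](C)(C)C(C)(C)C)C(C(O)(CO[Si](C)(C)C(C)(C)C)C(=O)OCC)C(=O)/C=C(/C)CC/C(O[Si](C)(C)C(C)(C)C)=C1\COC(=O)C(C)(C)C | intermediate
19 | tertiary C11 mesylate of 18 | C1[C@H](O[Si](C)(C)C(C)(C)C)C(C(OS(C)(=O)=O)(CO[Si](C)(C)C(C)(C)C)C(=O)OCC)C(=O)/C=C(/C)CC/C(O[Si](C)(C)C(C)(C)C)=C1\COC(=O)C(C)(C)C | intermediate
20 | (Z)-alkylidene keto ester (C7=C11, ethyl ester C12 cis to the C6 carbonyl, CH2OTBS cis to C8) | C1[C@H](O[Si](C)(C)C(C)(C)C)/C(=C(/C(=O)OCC)CO[Si](C)(C)C(C)(C)C)C(=O)/C=C(/C)CC/C(O[Si](C)(C)C(C)(C)C)=C1\COC(=O)C(C)(C)C | intermediate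
21 | (6R)-hydroxy ester, C6 carbinol of 20 | C1[C@H](O[Si](C)(C)C(C)(C)C)/C(=C(/C(=O)OCC)CO[Si](C)(C)C(C)(C)C)[C@H](O)/C=C(/C)CC/C(O[Si](C)(C)C(C)(C)C)=C1\COC(=O)C(C)(C)C | intermediate
22 | (4Z,6R,8S)-1,8,13-tris[(tert-butyldimethylsilyl)oxy]-14-(pivaloyloxy)germacra-1(10),4,7(11)-trien-12,6-olide (1(10)E) | C1[C@H](O[Si](C)(C)C(C)(C)C)C2=C(CO[Si](C)(C)C(C)(C)C)C(=O)O[C@@H]2/C=C(/C)CC/C(O[Si](C)(C)C(C)(C)C)=C1\COC(=O)C(C)(C)C | intermediate
23 | tetrabutylammonium C1 enolate of 22 | C1[C@H](O[Si](C)(C)C(C)(C)C)C2=C(CO[Si](C)(C)C(C)(C)C)C(=O)O[C@@H]2/C=C(/C)CC/C([O-])=C1\COC(=O)C(C)(C)C.CCCC[N+](CCCC)(CCCC)CCCC | intermediate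
24 | (4Z,6R,8S)-8,13-bis[(tert-butyldimethylsilyl)oxy]-1-oxogermacra-4,7(11),10(14)-trien-12,6-olide | C=C1C[C@H](O[Si](C)(C)C(C)(C)C)C2=C(CO[Si](C)(C)C(C)(C)C)C(=O)O[C@@H]2/C=C(/C)CCC1=O | intermediate
25 | (4Z,6R,8S)-8,13-dihydroxy-1-oxogermacra-4,7(11),10(14)-trien-12,6-olide | C=C1C[C@H](O)C2=C(CO)C(=O)O[C@@H]2/C=C(/C)CCC1=O | intermediate
26 | (4Z,6R,8S)-8,13-diacetoxy-1-oxogermacra-4,7(11),10(14)-trien-12,6-olide (CNP0239761.1) | C=C1C[C@H](OC(C)=O)C2=C(COC(C)=O)C(=O)O[C@@H]2/C=C(/C)CCC1=O | target

**Count and risks**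

Total step count: 16. Longest linear sequence: 11 steps (steps 1 to 3, then 9 to 16).

Steps most likely to fail:

1. Step 12. The elimination may place the ester trans to the C6 carbonyl (wrong C7=C11 geometry), so that ring closure in step 13 cannot occur; the preference argued above is not secure. Fallback: set out from 18 and close the lactone while C11 is still sp3. Reduction of the C6 ketone (NaBH4, CeCl3·7H2O, MeOH/THF, −78 °C) and spontaneous lactonisation should give the α-hydroxy-γ-lactone F2, the 6R epimer being separated at this stage. Dehydration of the tertiary alcohol toward C7 with the Burgess reagent (PhMe, 50 °C) then gives the butenolide, and the route is rejoined at 22.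

2. Step 10. Geometric control in the stepwise fragmentation may fail (C4=C5 formed E), and prolonged heating may drain the cyclodeca-1,5-diene into a divinylcyclohexane by Cope rearrangement. Fallback: set out from 16 and run the opening at the lowest temperature and shortest time that consume it, accepting the (2E,6E,9S)-isomer of 17, F1. The enone geometry is then set thermodynamically in a separate operation, by reversible conjugate addition of thiolate (PhSH, Et3N cat., THF, 40 °C), which should move F1 to the less strained ring-cis enone; the route is rejoined at 17.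

3. Step 13. Facial selectivity of hydride delivery may be poor or reversed, because both arms of the C6 ketone are alkenyl groups and the substrate's own bias may oppose the catalyst. Fallback: set out from 20 and use whichever reductant gives a single epimer. If that is the (6S)-hydroxy ester F3, it is kept from lactonising (cold neutral work-up) and inverted by Mitsunobu esterification (4-nitrobenzoic acid, PPh3, DIAD, THF, 0 °C) to the (6R)-4-nitrobenzoate F4. Methanolysis (K2CO3, MeOH, 0 °C) frees the 6R alkoxide, which closes onto the ethyl ester; the route is rejoined at 22.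

Further compounds
F1 | step 10 | (2E,6E,9S)-6,9-bis[(tert-butyldimethylsilyl)oxy]-3-methyl-7-[(pivaloyloxy)methyl]cyclodeca-2,6-dien-1-one | C1[C@H](O[Si](C)(C)C(C)(C)C)CC(=O)/C=C(\C)CC/C(O[Si](C)(C)C(C)(C)C)=C1\COC(=O)C(C)(C)C
F2 | step 12 | (6R,8S)-11-hydroxy-7,11-dihydro analogue of 22 (α-hydroxy-γ-lactone; epimers at C7 and C11) | C1[C@H](O[Si](C)(C)C(C)(C)C)C2C(O)(CO[Si](C)(C)C(C)(C)C)C(=O)O[C@@H]2/C=C(/C)CC/C(O[Si](C)(C)C(C)(C)C)=C1\COC(=O)C(C)(C)C
F3 | step 13 | (6S)-hydroxy ester, C6 epimer of 21 | C1[C@H](O[Si](C)(C)C(C)(C)C)/C(=C(/C(=O)OCC)CO[Si](C)(C)C(C)(C)C)[C@@H](O)/C=C(/C)CC/C(O[Si](C)(C)C(C)(C)C)=C1\COC(=O)C(C)(C)C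
F4 | step 13 | (6R)-4-nitrobenzoate of 21 | C1[C@H](O[Si](C)(C)C(C)(C)C)/C(=C(/C(=O)OCC)CO[Si](C)(C)C(C)(C)C)[C@H](OC(=O)c2ccc(cc2)[N+](=O)[O-])/C=C(/C)CC/C(O[Si](C)(C)C(C)(C)C)=C1\COC(=O)C(C)(C)C
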